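**Retrosynthetic overview**

1. The route rests on the quaternary lactone carbon C5. It carries the ring oxygen O1, the ester, the ring B benzyl group and C4, the carbon bearing ring A. A carbene at C5 can therefore take up O1 and then C4 from one 4-oxycinnamyl alcohol (oxonium ylide, then [2,3]-shift).
2. Target ⇒ (desilylation; C3 oxidation and enolisation) saturated γ-lactone ⇒ (O1–C2 oxidative lactonisation; hydroboration) tertiary α-hydroxy ester with a vinyl group (C3=C2) on C4 ⇒ (C5–O1 and C4–C5) ring B α-diazo ester + ring A cinnamyl alcohol.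
3. The diazo ester comes from methyl acetoacetate and the epoxy benzylic bromide of ring B by deacylative diazo transfer. The (R)-epoxide is set by Shi epoxidation of the prenyl arene made from 4-hydroxybenzaldehyde. The alcohol comes from methyl 4-hydroxycinnamate.
4. Ring order: oxirane (step 4), then the lactone ring (step 12, closed at O1–C2); both arenes are bought. Phenols are carried as triisopropylsilyl ethers so that they survive carbonate, DBU and enolate steps.
5. The vinyl group is taken to the lactone by hydroboration and the C3 oxygen is added afterwards, because a free C3 hydroxyl before ring closure would sit γ to the methyl ester and could lactonise onto it.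

Key step: step 10

Labels: O1, C2 (lactone carbonyl), C3, C4 (bears ring A) and C5 (quaternary) are the lactone ring atoms. TIPS = triisopropylsilyl; ArA = 4-(TIPS-oxy)phenyl (ring A); ArB = 3-{[(2R)-3,3-dimethyloxiran-2-yl]methyl}-4-(TIPS-oxy)phenyl (ring B).

Assumption: the sense of induction of Rh2(PTTL)4 at C5 cannot be predicted for this ylide; the catalyst is defined as the enantiomer that turns out to favour the (5R) series.

**Route**

Step 1
Reactants: 1 4-hydroxybenzaldehyde; 2 prenyl bromide (1-bromo-3-methylbut-2-ene)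
Product: 3 4-hydroxy-3-(3-methylbut-2-en-1-yl)benzaldehyde
Conditions: KOH, H2O, rt
Reagents that add atoms: none
Why: Ortho C-alkylation of a phenoxide with an allylic bromide in water, where hydrogen bonding to the phenoxide oxygen should steer attack through the ortho carbon; the O-prenyl ether and the 3,5-diprenyl compound are the expected by-products and are removed by chromatography.

Step 2
Reactants: 3 4-hydroxy-3-(3-methylbut-2-en-1-yl)benzaldehyde
Product: 4 3-(3-methylbut-2-en-1-yl)-4-(triisopropylsilyloxy)benzaldehyde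
Conditions: TIPSCl, imidazole, DMF, rt
Reagents that add atoms: triisopropylsilyl chloride, CC(C)[Si](Cl)(C(C)C)C(C)C
Why: Imidazole-promoted silylation of the phenol, with the bulky TIPS group chosen because it has to survive aqueous carbonate in step 4, DBU in step 7 and the enolate of step 13.

Step 3
Reactants: 4 3-(3-methylbut-2-en-1-yl)-4-(triisopropylsilyloxy)benzaldehyde
Product: 5 [3-(3-methylbut-2-en-1-yl)-4-(triisopropylsilyloxy)phenyl]methanol
Conditions: NaBH4, MeOH, 0 °C
Reagents that add atoms: none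
Why: Borohydride reduction of the aldehyde, so that the peroxymonosulfate of step 4 meets no oxidisable formyl group and the benzylic position is ready for activation.

Step 4
Reactants: 5 [3-(3-methylbut-2-en-1-yl)-4-(triisopropylsilyloxy)phenyl]methanol
Product: 6 [3-{[(2R)-3,3-dimethyloxiran-2-yl]methyl}-4-(triisopropylsilyloxy)phenyl]methanol (ArB–CH2OH)
Conditions: D-fructose-derived Shi ketone (30 mol %), KHSO5 (Oxone), K2CO3, Bu4NHSO4, Na2B4O7 buffer, MeCN/CH2(OMe)2/H2O, 0 °C
Reagents that add atoms: potassium peroxymonosulfate, [K+].[O-]S(=O)(=O)OO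
Why: Shi asymmetric epoxidation, in which the chiral dioxirane of the D-fructose-derived ketone should attack the trisubstituted prenyl alkene through the spiro transition state on the face that gives the (R)-epoxide (reagent control), while the basic buffer spares both the epoxide and the silyl ether.

Step 5
Reactants: 6 [3-{[(2R)-3,3-dimethyloxiran-2-yl]methyl}-4-(triisopropylsilyloxy)phenyl]methanol
Product: 7 {4-(bromomethyl)-2-{[(2R)-3,3-dimethyloxiran-2-yl]methyl}phenoxy}triisopropylsilane (ArB–CH2Br)
Conditions: CBr4, PPh3, 2,6-lutidine, CH2Cl2, 0 °C; used at once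
Reagents that add atoms: carbon tetrabromide, BrC(Br)(Br)Br
Why: Appel reaction, in which the alcohol is activated on phosphorus and displaced by bromide without acid, with lutidine scavenging traces of HBr so that the epoxide is not opened.

Step 6
Reactants: 7 {4-(bromomethyl)-2-{[(2R)-3,3-dimethyloxiran-2-yl]methyl}phenoxy}triisopropylsilane; 8 methyl acetoacetate
Product: 10 methyl 2-acetyl-3-ArB-propanoate (both C2 epimers), via sodium enolate of methyl acetoacetate 9 (not isolated)
Conditions: 8 (1.5 equiv), NaH, THF, 0 °C; then 7, 0 °C to rt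
Reagents that add atoms: none
Why: Acetoacetic ester alkylation of a stabilised enolate with a reactive benzylic bromide, in which excess enolate limits dialkylation and the soft nucleophile should leave the epoxide alone.

Step 7
Reactants: 10 methyl 2-acetyl-3-ArB-propanoate
Product: 11 methyl 2-diazo-3-ArB-propanoate
Conditions: 4-acetamidobenzenesulfonyl azide (p-ABSA), DBU, MeCN, 0 °C to rt
Reagents that add atoms: 4-acetamidobenzenesulfonyl azide, CC(=O)Nc1ccc(cc1)S(=O)(=O)N=[N+]=[N-]
Why: Deacylative Regitz diazo transfer, in which the β-keto ester enolate takes up the terminal nitrogens of the sulfonyl azide and the acetyl group leaves on the sulfonamide nitrogen, giving the α-alkyl-α-diazo ester.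

Step 8
Reactants: 12 methyl (E)-3-(4-hydroxyphenyl)prop-2-enoate (methyl 4-hydroxycinnamate)
Product: 13 methyl (E)-3-[4-(triisopropylsilyloxy)phenyl]prop-2-enoate
Conditions: TIPSCl, imidazole, DMF, rt
Reagents that add atoms: triisopropylsilyl chloride, CC(C)[Si](Cl)(C(C)C)C(C)C
Why: Imidazole-promoted silylation of the phenol.

Step 9
Reactants: 13 methyl (E)-3-[4-(triisopropylsilyloxy)phenyl]prop-2-enoate
Product: 14 (E)-3-[4-(triisopropylsilyloxy)phenyl]prop-2-en-1-ol (ArA–CH=CH–CH2OH)
Conditions: i-Bu2AlH (2.2 equiv), CH2Cl2, −78 to 0 °C; aqueous potassium sodium tartrate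
Reagents that add atoms: none
Why: DIBAL reduction of the conjugated ester in the 1,2-sense to the allylic alcohol, leaving the E alkene untouched.

Step 10
Reactants: 11 methyl 2-diazo-3-ArB-propanoate; 14 (E)-3-[4-(triisopropylsilyloxy)phenyl]prop-2-en-1-ol
Product: 16 methyl (2R)-2-(ArB-methyl)-2-hydroxy-3-ArA-pent-4-enoate (ester C2 = lactone C5, ester C3 = lactone C4; both C4 epimers), via oxonium ylide 15 (not isolated)
Conditions: Rh2(PTTL)4 (dirhodium tetrakis[N-phthaloyl-tert-leucinate], 1 mol %, enantiomer giving the (2R)-hydroxy ester), 14 (2 equiv), 4 Å molecular sieves, toluene, −78 °C, 11 added slowly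
Reagents that add atoms: none
Why: Proposed new method: Rh2(PTTL)4 (divalent rhodium) should decompose diazo ester 11 at −78 °C to an electrophilic carbene at C5 that is captured by the hydroxyl oxygen of 14 to give the rhodium-associated oxonium ylide 15, which rearranges through a five-membered envelope transition state in which C5 bonds to the aryl-bearing alkene carbon (C4) while the O–CH2 bond breaks, so that C5–O1 and C4–C5 form in one operation and the former CH–CH2 unit is left as the vinyl group C3=C2. The closest known reaction type is the dirhodium-catalysed tandem oxonium ylide formation and [2,3]-sigmatropic rearrangement of aryldiazoacetates with substituted allylic alcohols, together with the low-temperature intermolecular carbene chemistry of α-alkyl-α-diazo esters under this bulky carboxylate catalyst; the combination of an alkyl-substituted carbene with a primary allylic alcohol is not established. No ring is closed. The configuration at C5 is to be set by the chiral carboxylate ligand sphere, which distinguishes the two faces of the ylide carbon while the metal is still attached, whereas C4 forms without control and does not matter because it becomes sp2 in step 14. The step needs the [2,3]-shift to win over 1,2-proton transfer in the ylide (net O–H insertion), over 1,2-hydride migration in the carbene, over the [1,2]-shift to the linear isomer and over attack on the epoxide oxygen: the 4-silyloxyphenyl group at the allyl terminus stabilises the positive charge that builds up as the O–CH2 bond breaks and so should lower the barrier to the shift, the bulky phthalimido ligands and −78 °C disfavour hydride migration, and the excess of the more nucleophilic hydroxyl should outcompete the hindered trisubstituted epoxide.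

Step 11
Reactants: 16 methyl (2R)-2-(ArB-methyl)-2-hydroxy-3-ArA-pent-4-enoate
Product: 18 methyl (2R)-2-(ArB-methyl)-2,5-dihydroxy-3-ArA-pentanoate (both C4 epimers), via alkylborane 17 (not isolated)
Conditions: 9-BBN (3 equiv), THF, 0 °C to rt; then NaBO3·4H2O, H2O, rt
Reagents that add atoms: sodium perborate, [Na+].[Na+].O[B-]1(O)OO[B-](O)(O)OO1
Why: Anti-Markovnikov hydroboration–oxidation of the terminal vinyl group places the hydroxyl on C2 only, and 9-BBN with the mild perborate oxidation should leave the ester, the epoxide and the aryl silyl ethers alone.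

Step 12
Reactants: 18 methyl (2R)-2-(ArB-methyl)-2,5-dihydroxy-3-ArA-pentanoate
Product: 21 (5R)-5-(ArB-methyl)-5-(methoxycarbonyl)-4-ArA-oxolan-2-one (both C4 epimers), via hydroxy aldehyde 19 (not isolated), via lactol 20 (not isolated)
Conditions: TEMPO (20 mol %), PhI(OAc)2 (2.5 equiv), CH2Cl2, rt
Reagents that add atoms: none
Why: TEMPO/PhI(OAc)2 oxidative lactonisation of a 1,4-diol, in which the oxoammonium salt oxidises only the primary alcohol, the aldehyde is trapped by the tertiary C5 hydroxyl as the five-membered lactol (5-exo-trig addition to the carbonyl) and a second oxidation gives the γ-lactone, forming O1–C2.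

Step 13
Reactants: 21 (5R)-5-(ArB-methyl)-5-(methoxycarbonyl)-4-ArA-oxolan-2-one
Product: 23 (5R)-5-(ArB-methyl)-3-hydroxy-5-(methoxycarbonyl)-4-ArA-oxolan-2-one (mixture at C3 and C4), via potassium enolate 22 (not isolated)
Conditions: KN(SiMe3)2, THF, −78 °C; then 2-(phenylsulfonyl)-3-phenyloxaziridine, −78 °C; NH4Cl
Reagents that add atoms: 2-(phenylsulfonyl)-3-phenyloxaziridine, O=S(=O)(c1ccccc1)N1OC1c1ccccc1
Why: Davis enolate hydroxylation at C3, the only enolisable position because the ester sits on the fully substituted C5, with the configuration of the new carbinol irrelevant since it is oxidised in step 14.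

Step 14
Reactants: 23 (5R)-5-(ArB-methyl)-3-hydroxy-5-(methoxycarbonyl)-4-ArA-oxolan-2-one
Product: 25 methyl (2R)-2-(ArB-methyl)-4-hydroxy-5-oxo-3-ArA-2H-furan-2-carboxylate (bis-TIPS ether of the target), via keto lactone 24 (not isolated)
Conditions: Dess–Martin periodinane, NaHCO3, CH2Cl2, 0 °C to rt
Reagents that add atoms: none
Why: Dess–Martin oxidation of the secondary alcohol gives the α-keto lactone, which should tautomerise toward C4 to the aryl-conjugated enol and so erase the C4 stereocentre, while bicarbonate buffers the acetic acid to protect the epoxide.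

Step 15
Reactants: 25 methyl (2R)-2-(ArB-methyl)-4-hydroxy-5-oxo-3-ArA-2H-furan-2-carboxylate
Product: 26 methyl (2R)-2-[[3-[[(2R)-3,3-dimethyloxiran-2-yl]methyl]-4-hydroxyphenyl]methyl]-4-hydroxy-3-(4-hydroxyphenyl)-5-oxo-2H-furan-2-carboxylate (target)
Conditions: Bu4NF, AcOH (1:1, 3.5 equiv each), THF, 0 °C to rt; pH 7 buffer work-up
Reagents that add atoms: none
Why: Fluoride desilylation of the two aryl silyl ethers with an equimolar amount of acetic acid, so that each phenoxide is protonated as it forms and should not open the neighbouring epoxide to a dihydrobenzofuran.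

**Compound list**

1 | 4-hydroxybenzaldehyde | O=Cc1ccc(O)cc1 | starting material
2 | prenyl bromide | CC(C)=CCBr | starting material
3 | 4-hydroxy-3-(3-methylbut-2-en-1-yl)benzaldehyde | O=Cc1ccc(O)c(CC=C(C)C)c1 | intermediate
4 | 3-(3-methylbut-2-en-1-yl)-4-(triisopropylsilyloxy)benzaldehyde | O=Cc1ccc(O[Si](C(C)C)(C(C)C)C(C)C)c(CC=C(C)C)c1 | intermediate
5 | [3-(3-methylbut-2-en-1-yl)-4-(triisopropylsilyloxy)phenyl]methanol | OCc1ccc(O[Si](C(C)C)(C(C)C)C(C)C)c(CC=C(C)C)c1 | intermediate
6 | [3-{[(2R)-3,3-dimethyloxiran-2-yl]methyl}-4-(triisopropylsilyloxy)phenyl]methanol | OCc1ccc(O[Si](C(C)C)(C(C)C)C(C)C)c(C[C@H]2OC2(C)C)c1 | intermediate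
7 | {4-(bromomethyl)-2-{[(2R)-3,3-dimethyloxiran-2-yl]methyl}phenoxy}triisopropylsilane | BrCc1ccc(O[Si](C(C)C)(C(C)C)C(C)C)c(C[C@H]2OC2(C)C)c1 | intermediate
8 | methyl acetoacetate | CC(=O)CC(=O)OC | starting material
9 | sodium enolate of methyl acetoacetate | [Na+].COC(=O)C=C(C)[O-] | intermediate (not isolated)
10 | methyl 2-acetyl-3-ArB-propanoate (both C2 epimers) | COC(=O)C(Cc1ccc(O[Si](C(C)C)(C(C)C)C(C)C)c(C[C@H]2OC2(C)C)c1)C(C)=O | intermediate
11 | methyl 2-diazo-3-ArB-propanoate | COC(=O)C(=[N+]=[N-])Cc1ccc(O[Si](C(C)C)(C(C)C)C(C)C)c(C[C@H]2OC2(C)C)c1 | intermediate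
12 | methyl (E)-3-(4-hydroxyphenyl)prop-2-enoate | COC(=O)/C=C/c1ccc(O)cc1 | starting material
13 | methyl (E)-3-[4-(triisopropylsilyloxy)phenyl]prop-2-enoate | COC(=O)/C=C/c1ccc(O[Si](C(C)C)(C(C)C)C(C)C)cc1 | intermediate
14 | (E)-3-[4-(triisopropylsilyloxy)phenyl]prop-2-en-1-ol | OC/C=C/c1ccc(O[Si](C(C)C)(C(C)C)C(C)C)cc1 | intermediate
15 | oxonium ylide from the carbene of 11 and alcohol 14 (drawn as the free zwitterion; rhodium-associated in the flask) | COC(=O)[C-](Cc1ccc(O[Si](C(C)C)(C(C)C)C(C)C)c(C[C@H]2OC2(C)C)c1)[OH+]C/C=C/c1ccc(O[Si](C(C)C)(C(C)C)C(C)C)cc1 | intermediate (not isolated)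
16 | methyl (2R)-2-(ArB-methyl)-2-hydroxy-3-ArA-pent-4-enoate (both C4 epimers) | COC(=O)[C@@](O)(Cc1ccc(O[Si](C(C)C)(C(C)C)C(C)C)c(C[C@H]2OC2(C)C)c1)C(C=C)c1ccc(O[Si](C(C)C)(C(C)C)C(C)C)cc1 | intermediate
17 | B-alkyl-9-borabicyclo[3.3.1]nonane from 16 (boron on C2) | COC(=O)[C@@](O)(Cc1ccc(O[Si](C(C)C)(C(C)C)C(C)C)c(C[C@H]2OC2(C)C)c1)C(CCB1C2CCCC1CCC2)c1ccc(O[Si](C(C)C)(C(C)C)C(C)C)cc1 | intermediate (not isolated)
18 | methyl (2R)-2-(ArB-methyl)-2,5-dihydroxy-3-ArA-pentanoate | COC(=O)[C@@](O)(Cc1ccc(O[Si](C(C)C)(C(C)C)C(C)C)c(C[C@H]2OC2(C)C)c1)C(CCO)c1ccc(O[Si](C(C)C)(C(C)C)C(C)C)cc1 | intermediate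
19 | methyl (2R)-2-(ArB-methyl)-2-hydroxy-5-oxo-3-ArA-pentanoate | COC(=O)[C@@](O)(Cc1ccc(O[Si](C(C)C)(C(C)C)C(C)C)c(C[C@H]2OC2(C)C)c1)C(CC=O)c1ccc(O[Si](C(C)C)(C(C)C)C(C)C)cc1 | intermediate (not isolated)
20 | (5R)-5-(ArB-methyl)-5-(methoxycarbonyl)-4-ArA-oxolan-2-ol (lactol) | COC(=O)[C@]1(Cc2ccc(O[Si](C(C)C)(C(C)C)C(C)C)c(C[C@H]3OC3(C)C)c2)OC(O)CC1c1ccc(O[Si](C(C)C)(C(C)C)C(C)C)cc1 | intermediate (not isolated)
21 | (5R)-5-(ArB-methyl)-5-(methoxycarbonyl)-4-ArA-oxolan-2-one | COC(=O)[C@]1(Cc2ccc(O[Si](C(C)C)(C(C)C)C(C)C)c(C[C@H]3OC3(C)C)c2)OC(=O)CC1c1ccc(O[Si](C(C)C)(C(C)C)C(C)C)cc1 | intermediate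
22 | potassium enolate of lactone 21 | [K+].COC(=O)[C@]1(Cc2ccc(O[Si](C(C)C)(C(C)C)C(C)C)c(C[C@H]3OC3(C)C)c2)OC([O-])=CC1c1ccc(O[Si](C(C)C)(C(C)C)C(C)C)cc1 | intermediate (not isolated)
23 | (5R)-5-(ArB-methyl)-3-hydroxy-5-(methoxycarbonyl)-4-ArA-oxolan-2-one | COC(=O)[C@]1(Cc2ccc(O[Si](C(C)C)(C(C)C)C(C)C)c(C[C@H]3OC3(C)C)c2)OC(=O)C(O)C1c1ccc(O[Si](C(C)C)(C(C)C)C(C)C)cc1 | intermediate
24 | (5R)-5-(ArB-methyl)-5-(methoxycarbonyl)-4-ArA-oxolane-2,3-dione (keto tautomer) | COC(=O)[C@]1(Cc2ccc(O[Si](C(C)C)(C(C)C)C(C)C)c(C[C@H]3OC3(C)C)c2)OC(=O)C(=O)C1c1ccc(O[Si](C(C)C)(C(C)C)C(C)C)cc1 | intermediate (not isolated)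
25 | methyl (2R)-2-(ArB-methyl)-4-hydroxy-5-oxo-3-ArA-2H-furan-2-carboxylate | COC(=O)[C@]1(Cc2ccc(O[Si](C(C)C)(C(C)C)C(C)C)c(C[C@H]3OC3(C)C)c2)OC(=O)C(O)=C1c1ccc(O[Si](C(C)C)(C(C)C)C(C)C)cc1 | intermediate
26 | methyl (2R)-2-[[3-[[(2R)-3,3-dimethyloxiran-2-yl]methyl]-4-hydroxyphenyl]methyl]-4-hydroxy-3-(4-hydroxyphenyl)-5-oxo-2H-furan-2-carboxylate | COC(=O)[C@]1(Cc2ccc(O)c(C[C@H]3OC3(C)C)c2)OC(=O)C(O)=C1c1ccc(O)cc1 | target

**Step count and risks**

Total steps: 15. Longest linear sequence: 13 (steps 1–7 and 10–15); steps 8 and 9 make the second fragment.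

Steps most likely to fail:

1. Step 10. Proton transfer within the ylide (net O–H insertion) or hydride migration in the carbene may outrun the [2,3]-shift, and facial discrimination at C5 may be poor. The fallback sets out from 11 and 14 and returns at 16.
   - O–H insertion under copper catalysis (Cu(MeCN)4PF6, monovalent copper, CH2Cl2, rt), a known reaction of α-diazo esters with alcohols, gives methyl 3-ArB-2-{[(E)-3-ArA-prop-2-en-1-yl]oxy}propanoate F1. The same ether can be recovered from the crude product of step 10 if insertion dominates there.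
   - LiN(i-Pr)2 in THF at −78 °C forms the lithium enolate of this ether F2. Its ester-enolate [2,3]-Wittig rearrangement makes the same C4–C5 bond and tertiary alkoxide, giving 16 together with its C5 epimer, methyl (2S)-2-(ArB-methyl)-2-hydroxy-3-ArA-pent-4-enoate F3.
   - No catalyst controls C5 in this variant. Because the epoxide centre is fixed, the (5R) and (5S) series are diastereomers; they would be carried through steps 11–14 and separated by preparative HPLC at the stage of 25, where C5 and the epoxide carbon are the only stereocentres left.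

2. Step 15. The ring B phenoxide released on desilylation may open the adjacent epoxide before it is protonated. The fallback sets out from 25 and returns at 26.
   - CsF and Ac2O in DMF at 0 °C exchange silyl for acetyl: each phenoxide is acetylated as it is released and the enol is acetylated as well. This gives methyl (2R)-4-acetoxy-2-[[4-acetoxy-3-[[(2R)-3,3-dimethyloxiran-2-yl]methyl]phenyl]methyl]-3-(4-acetoxyphenyl)-5-oxo-2H-furan-2-carboxylate F4.
   - Immobilised Candida antarctica lipase B with n-butanol in t-BuOMe at rt then removes the three acetyl groups by transesterification at neutral pH, so that no phenoxide is present next to the epoxide.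

3. Step 5. Ionisation of the electron-rich benzylic bromide or adventitious HBr may open the epoxide, or the bromide may decompose before it is alkylated. The fallback sets out from 6 and returns at 10.
   - MnO2 in CH2Cl2 oxidises the benzylic alcohol to 3-{[(2R)-3,3-dimethyloxiran-2-yl]methyl}-4-(triisopropylsilyloxy)benzaldehyde F5.
   - With 8, the Hantzsch ester (diethyl 2,6-dimethyl-1,4-dihydropyridine-3,5-dicarboxylate) and catalytic L-proline in MeOH at rt, Knoevenagel condensation gives methyl 2-acetyl-3-ArB-prop-2-enoate F6, which is reduced in the same flask by hydride transfer to 10. No benzylic halide is made.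

**Further compounds**

F1 | step 10 | methyl 3-ArB-2-{[(E)-3-ArA-prop-2-en-1-yl]oxy}propanoate | COC(=O)C(Cc1ccc(O[Si](C(C)C)(C(C)C)C(C)C)c(C[C@H]2OC2(C)C)c1)OC/C=C/c1ccc(O[Si](C(C)C)(C(C)C)C(C)C)cc1
F2 | step 10 | lithium enolate of F1 | [Li+].COC([O-])=C(Cc1ccc(O[Si](C(C)C)(C(C)C)C(C)C)c(C[C@H]2OC2(C)C)c1)OC/C=C/c1ccc(O[Si](C(C)C)(C(C)C)C(C)C)cc1
F3 | step 10 | methyl (2S)-2-(ArB-methyl)-2-hydroxy-3-ArA-pent-4-enoate (C5 epimer of 16) | COC(=O)[C@](O)(Cc1ccc(O[Si](C(C)C)(C(C)C)C(C)C)c(C[C@H]2OC2(C)C)c1)C(C=C)c1ccc(O[Si](C(C)C)(C(C)C)C(C)C)cc1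
F4 | step 15 | methyl (2R)-4-acetoxy-2-[[4-acetoxy-3-[[(2R)-3,3-dimethyloxiran-2-yl]methyl]phenyl]methyl]-3-(4-acetoxyphenyl)-5-oxo-2H-furan-2-carboxylate | COC(=O)[C@]1(Cc2ccc(OC(C)=O)c(C[C@H]3OC3(C)C)c2)OC(=O)C(OC(C)=O)=C1c1ccc(OC(C)=O)cc1
F5 | step 5 | 3-{[(2R)-3,3-dimethyloxiran-2-yl]methyl}-4-(triisopropylsilyloxy)benzaldehyde | O=Cc1ccc(O[Si](C(C)C)(C(C)C)C(C)C)c(C[C@H]2OC2(C)C)c1
F6 | step 5 | methyl 2-acetyl-3-ArB-prop-2-enoate | COC(=O)C(=Cc1ccc(O[Si](C(C)C)(C(C)C)C(C)C)c(C[C@H]2OC2(C)C)c1)C(C)=O
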